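**Plan**
- Retrosynthesis: the C10' ester level and C11=C12 (Horner–Wadsworth–Emmons) are cut first, then C8–C9 and C8–H (alkenyllithium and hydride on a lactone carbonyl), then C1–C6 and O1–C8 together, and last C5–C6 (acetylide addition) and C3–C4 (allylation).
- Enabling feature: C6, the fully substituted carbon shared by ring A (C1–C6) and ring B (O1, C5–C8), lies between quaternary C1 and oxygen-bearing quaternary C5. As the β-carbon of a C6≡C7 ynoate it can accept a tertiary C1 radical, and O1 on C5 is then placed to acylate at C8.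
- Forward: the open chain C1–C8 is built, rings A and B close together in step 7, the lactone is turned into the 2,5-dihydrofuran carrying C9–C11, and the C12–C10' polyene is joined by olefination and reduced.
- Stereochemistry: C3 from reagent-controlled allylboration; C5 from C3 by chelation-controlled 1,3-anti addition; C8 at hydride delivery to a furylium ion (weak substrate control, epimer separated); C9=C10 (Z) from trans-hydroalumination/iodination of but-2-yn-1-ol; the other alkenes from the C10-dialdehyde and E-selective olefinations.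

Key step: step 7

Remark: atoms carry carotenoid numbers (C1 gem-dimethyl carbon, C3 carbinol, C5 O-bearing quaternary carbon, C6=C7 ring alkene, C8 the O-bearing CH, then C9–C15 and C15'–C10' along the chain). The C9=C10 bond of the given structure has C8 and C11 cis (Z), and this is taken as intended.

**Route**

Step 1
Reactants: 1 3-methylbut-2-enal
Product: 2 (4R)-6-methylhepta-1,5-dien-4-ol
Conditions: (+)-Ipc2B(allyl), Et2O, −78 °C; then NaOH, H2O2
Reagents that add atoms: (+)-B-allyldiisopinocampheylborane, C=CCB([C@H]1C[C@H]2C[C@@H]([C@@H]1C)C2(C)C)[C@H]1C[C@H]2C[C@@H]([C@@H]1C)C2(C)C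
Why: Brown allylboration through a chair transition state, with the isopinocampheyl groups of this enantiomer (the one that gives (R)-1-phenylbut-3-en-1-ol from benzaldehyde) directing allyl to the Re face, so that C3 is set as R by reagent control and the enal reacts by 1,2-addition only.

Step 2
Reactants: 2 (4R)-6-methylhepta-1,5-dien-4-ol
Product: 3 (4R)-4-[(4-methoxybenzyl)oxy]-6-methylhepta-1,5-diene
Conditions: NaH, 4-methoxybenzyl chloride, Bu4NI (cat.), THF/DMF, 0 °C to rt
Reagents that add atoms: 4-methoxybenzyl chloride, COc1ccc(CCl)cc1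
Why: Williamson etherification of the alkoxide, basic throughout so that the ionisable allylic C3–O bond is not disturbed, installing an ether oxygen able to chelate in step 4.

Step 3
Reactants: 3 (4R)-4-[(4-methoxybenzyl)oxy]-6-methylhepta-1,5-diene
Product: 4 (4R)-4-[(4-methoxybenzyl)oxy]-6-methylhept-5-en-2-one
Conditions: PdCl2 (10 mol %), CuCl, O2 (1 atm), DMF/H2O, rt
Reagents that add atoms: water, O
Why: Tsuji–Wacker oxidation, in which Markovnikov hydroxypalladation of the monosubstituted alkene of a homoallylic ether gives the methyl ketone while the trisubstituted alkene is inert.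

Step 4
Reactants: 4 (4R)-4-[(4-methoxybenzyl)oxy]-6-methylhept-5-en-2-one, 5 ethyl propiolate
Product: 7 ethyl (4R,6R)-4-hydroxy-6-[(4-methoxybenzyl)oxy]-4,8-dimethylnon-7-en-2-ynoate, via lithium acetylide 6 (not isolated)
Conditions: 5, LiN(SiMe3)2, Et2O, −78 °C; 4 precomplexed with MgBr2·OEt2 in CH2Cl2, −78 °C; AcOH quench at −78 °C
Reagents that add atoms: none
Why: Chelation-controlled 1,2-addition, in which magnesium bridges the ketone and ether oxygens in a six-membered half-chair with the C3 alkenyl group equatorial and the small acetylide attacks axially (the sense of a Narasaka–Prasad reduction), giving the 1,3-anti relationship (C5 R); any C5 epimer is to be removed by chromatography.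

Step 5
Reactants: 7 ethyl (4R,6R)-4-hydroxy-6-[(4-methoxybenzyl)oxy]-4,8-dimethylnon-7-en-2-ynoate
Product: 8 ethyl (4R,6R)-4,6-dihydroxy-4,8-dimethylnon-7-en-2-ynoate
Conditions: DDQ, CH2Cl2/pH 7 buffer (10:1), 0 °C
Reagents that add atoms: none
Why: Oxidative cleavage of the 4-methoxybenzyl ether by hydride abstraction and hydrolysis, under near-neutral conditions that leave the ynoate, the trisubstituted alkene and both carbinols untouched.

Step 6
Reactants: 8 ethyl (4R,6R)-4,6-dihydroxy-4,8-dimethylnon-7-en-2-ynoate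
Product: 9 ethyl (4R,6R)-6-[(tert-butyldimethylsilyl)oxy]-4-hydroxy-4,8-dimethylnon-7-en-2-ynoate
Conditions: TBSOTf (1.05 equiv), 2,6-lutidine, CH2Cl2, −78 °C
Reagents that add atoms: tert-butyldimethylsilyl triflate, CC(C)(C)[Si](C)(C)OS(=O)(=O)C(F)(F)F
Why: Silylation of the secondary allylic hydroxyl in preference to the hindered tertiary propargylic one, with a base too hindered to add to the ynoate or to trigger oxa-Michael closure of the C3 oxygen onto C6.

Step 7
Reactants: 9 ethyl (4R,6R)-6-[(tert-butyldimethylsilyl)oxy]-4-hydroxy-4,8-dimethylnon-7-en-2-ynoate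
Product: 12 (6S,7aR)-6-[(tert-butyldimethylsilyl)oxy]-4,4,7a-trimethyl-5,6,7,7a-tetrahydro-1-benzofuran-2(4H)-one (O-TBS loliolide), via (E)-hydroxy enoate 10 (not isolated), via (Z)-hydroxy enoate 11 (not isolated)
Conditions: Fe(acac)3 (0.3 equiv), PhSiH3 (2.5 equiv), EtOH/(CH2OH)2 (5:1), 60 °C; then acetone, hν (300 nm), PPTS (cat.), rt
Reagents that add atoms: none
Why: Proposed new method: an iron hydride formed from Fe(acac)3 and PhSiH3 transfers a hydrogen atom to C2 of the electron-rich C1=C2 alkene, the tertiary C1 radical adds to C6 (the β-carbon of the ynoate), and the α-ester vinyl radical at C7 is reduced by divalent iron and protonated by ethanol to give enoates 10 and 11. The closest known reaction type is the iron-hydride hydrogen-atom-transfer reductive coupling of alkenes with conjugated alkenes (intramolecular Giese cyclisation), and 6-exo-dig additions of carbon radicals to alkynoates are established under tin hydride conditions, so only the alkynoate acceptor under iron hydride conditions is extrapolated. Ring A closes 6-exo-dig (C1–C6) and ring B closes by 5-exo-trig acyl substitution of the C5 hydroxyl on the ester (O1–C8), which only the (Z)-enoate 11 can reach; sensitised irradiation interconverts 10 and 11 (photodeconjugation is impossible because C1 and C5 carry no hydrogen) and lactonisation drains the mixture to 12. No stereocentre is created; C3 and C5 pass through unchanged and the C6=C7 geometry is fixed by the ring. The step needs hydrogen-atom transfer to the trisubstituted alkene and not to the ynoate, and 6-exo attack at C6 and not 7-endo attack at C7. These are secured by the preference of the metal hydride for the electron-rich alkene, by the match of the nucleophilic tertiary radical with the electron-poor β-carbon, and by the silyl ether, which keeps the C3 oxygen from adding to the ynoate.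

Step 8
Reactants: 13 but-2-yn-1-ol
Product: 14 (2Z)-3-iodobut-2-en-1-ol
Conditions: NaAlH2(OCH2CH2OMe)2 (Red-Al), THF, 0 °C to rt; EtOAc; then I2, −78 °C
Reagents that add atoms: iodine, II
Why: Hydroxyl-directed trans-hydroalumination places aluminium at C3 in a five-membered alkoxyaluminate, and iodinolysis with retention gives the iodide with iodine cis to CH2OH, which later fixes C8 cis to C11 across C9=C10.

Step 9
Reactants: 14 (2Z)-3-iodobut-2-en-1-ol
Product: 15 {[(2Z)-3-iodobut-2-en-1-yl]oxy}tri(propan-2-yl)silane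
Conditions: i-Pr3SiCl, imidazole, DMF, rt
Reagents that add atoms: triisopropylsilyl chloride, CC(C)[Si](Cl)(C(C)C)C(C)C
Why: Standard silylation of a primary alcohol; the bulky triisopropylsilyl group is chosen because it resists 1,4 O-to-C silyl migration in the derived cis-γ-silyloxy alkenyllithium and survives BF3·OEt2 at low temperature.

Step 10
Reactants: 15 {[(2Z)-3-iodobut-2-en-1-yl]oxy}tri(propan-2-yl)silane, 12 O-TBS loliolide
Product: 17 (6S,7aR)-6-[(tert-butyldimethylsilyl)oxy]-4,4,7a-trimethyl-2-{(2Z)-4-[(triisopropylsilyl)oxy]but-2-en-2-yl}-2,4,5,6,7,7a-hexahydro-1-benzofuran-2-ol (both C8 anomers), via alkenyllithium 16 (not isolated)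
Conditions: 15, t-BuLi (2 equiv), Et2O, −78 °C; then 12, −78 °C; H2O quench; used crude
Reagents that add atoms: none
Why: Iodine–lithium exchange with retention of alkene geometry, then 1,2-addition to the lactone carbonyl; conjugate addition is blocked because C6 is fully substituted, the lactone has no enolisable hydrogen, and the tetrahedral lithium alkoxide does not collapse at −78 °C, so a single addition is expected.

Step 11
Reactants: 17 hemiketal (both C8 anomers)
Product: 18 tert-butyl(dimethyl){[(2R,6S,7aR)-4,4,7a-trimethyl-2-{(2Z)-4-[(triisopropylsilyl)oxy]but-2-en-2-yl}-2,4,5,6,7,7a-hexahydro-1-benzofuran-6-yl]oxy}silane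
Conditions: Et3SiH (excess), BF3·OEt2, CH2Cl2, −78 °C
Reagents that add atoms: none
Why: Kishi-type ionic reduction in which BF3·OEt2 ionises the hemiketal to a 2-alkenyl-2H-furylium (oxocarbenium) ion and Et3SiH delivers hydride to C8, the carbon of highest positive charge; the two faces differ only in the C5 methyl against the C4 methylene of ring A, so induction is expected to be weak and the 8R epimer (hydride syn to the C5 methyl) is to be separated from its C8 epimer by chromatography here.

Step 12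
Reactants: 18 bis-silyl ether
Product: 19 (2R,6S,7aR)-2-[(2Z)-4-hydroxybut-2-en-2-yl]-4,4,7a-trimethyl-2,4,5,6,7,7a-hexahydro-1-benzofuran-6-ol
Conditions: Bu4NF, THF, rt
Reagents that add atoms: none
Why: Fluoride cleavage of both silyl ethers under non-acidic conditions, which spare the bis-allylic C8–O1 ether and the C8 configuration.

Step 13
Reactants: 19 diol
Product: 20 (2Z)-3-[(2R,6S,7aR)-6-hydroxy-4,4,7a-trimethyl-2,4,5,6,7,7a-hexahydro-1-benzofuran-2-yl]but-2-enal
Conditions: MnO2 (activated), CH2Cl2, rt, dark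
Reagents that add atoms: none
Why: MnO2 oxidises only the allylic primary alcohol, leaves the non-allylic secondary C3 hydroxyl untouched, and under neutral conditions is expected to keep the Z geometry at C9=C10.

Step 14
Reactants: 21 (2E,4E,6E)-2,7-dimethylocta-2,4,6-trienedial (C10-dialdehyde)
Product: 22 ethyl (2E,4E,6E,8E)-4,9-dimethyl-10-oxodeca-2,4,6,8-tetraenoate
Conditions: Ph3P=CHCO2Et (1 equiv), 21 in excess, PhMe, 60 °C
Reagents that add atoms: (ethoxycarbonylmethylene)triphenylphosphorane, CCOC(=O)C=P(c1ccccc1)(c1ccccc1)c1ccccc1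
Why: Wittig olefination with a stabilised ylide is E-selective and base-free, and a deficit of ylide stops at the mono-adduct, with unreacted dialdehyde recovered.

Step 15
Reactants: 22 ester aldehyde
Product: 23 ethyl (2E,4E,6E,8E)-10-hydroxy-4,9-dimethyldeca-2,4,6,8-tetraenoate
Conditions: NaBH4, EtOH/THF, 0 °C
Reagents that add atoms: none
Why: Borohydride 1,2-reduction of the aldehyde is much faster than any reaction of the conjugated ester.

Step 16
Reactants: 23 hydroxy ester
Product: 24 ethyl (2E,4E,6E,8E)-10-bromo-4,9-dimethyldeca-2,4,6,8-tetraenoate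
Conditions: PBr3, pyridine (cat.), Et2O, −10 °C; used at once
Reagents that add atoms: phosphorus tribromide, BrP(Br)Br
Why: Conversion of a primary allylic alcohol into the bromide by SN2 displacement of the phosphite ester, the standard entry to polyenyl phosphonates.

Step 17
Reactants: 24 bromo ester
Product: 25 ethyl (2E,4E,6E,8E)-10-(diethoxyphosphoryl)-4,9-dimethyldeca-2,4,6,8-tetraenoate
Conditions: P(OEt)3, PhMe, 100 °C
Reagents that add atoms: triethyl phosphite, CCOP(OCC)OCC
Why: Michaelis–Arbuzov reaction of a reactive primary allylic bromide.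

Step 18
Reactants: 20 enal, 25 phosphonate
Product: 27 ethyl (2E,4E,6E,8E,10E,12Z)-13-[(2R,6S,7aR)-6-hydroxy-4,4,7a-trimethyl-2,4,5,6,7,7a-hexahydro-1-benzofuran-2-yl]-4,9-dimethyltetradeca-2,4,6,8,10,12-hexaenoate, via sodium phosphonate carbanion 26 (not isolated)
Conditions: 25 (1.4 equiv), NaN(SiMe3)2, THF, −78 °C; then 20, −78 to 0 °C, dark
Reagents that add atoms: none
Why: Horner–Wadsworth–Emmons olefination with a vinylogous ester-stabilised phosphonate anion forms C11=C12 with E selectivity; the delocalised anion is too weak a base to deprotonate the free C3 hydroxyl and, added cold, should attack the aldehyde faster than it removes the C8 hydrogen.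

Step 19
Reactants: 27 polyene ester
Product: 28 (2E,4E,6E,8E,10E,12Z)-13-[(2R,6S,7aR)-6-hydroxy-4,4,7a-trimethyl-2,4,5,6,7,7a-hexahydro-1-benzofuran-2-yl]-4,9-dimethyltetradeca-2,4,6,8,10,12-hexaen-1-ol (target)
Conditions: i-Bu2AlH (excess), CH2Cl2, −78 °C; aq. KNaC4H4O6 (Rochelle salt); dark, argon
Reagents that add atoms: none
Why: 1,2-Reduction of the conjugated ester to the allylic alcohol, with a neutral tartrate work-up that avoids acid-induced epimerisation at C8 or isomerisation of the polyene.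

**Compound list**
1 | 3-methylbut-2-enal | CC(C)=CC=O | starting material
2 | (4R)-6-methylhepta-1,5-dien-4-ol | C=CC[C@@H](O)C=C(C)C | intermediate
3 | (4R)-4-[(4-methoxybenzyl)oxy]-6-methylhepta-1,5-diene | C=CC[C@@H](OCc1ccc(OC)cc1)C=C(C)C | intermediate
4 | (4R)-4-[(4-methoxybenzyl)oxy]-6-methylhept-5-en-2-one | CC(=O)C[C@@H](OCc1ccc(OC)cc1)C=C(C)C | intermediate
5 | ethyl propiolate | C#CC(=O)OCC | starting material
6 | ethyl 3-lithioprop-2-ynoate | [Li]C#CC(=O)OCC | intermediate (not isolated)
7 | ethyl (4R,6R)-4-hydroxy-6-[(4-methoxybenzyl)oxy]-4,8-dimethylnon-7-en-2-ynoate | CCOC(=O)C#C[C@](C)(O)C[C@@H](OCc1ccc(OC)cc1)C=C(C)C | intermediate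
8 | ethyl (4R,6R)-4,6-dihydroxy-4,8-dimethylnon-7-en-2-ynoate | CCOC(=O)C#C[C@](C)(O)C[C@@H](O)C=C(C)C | intermediate
9 | ethyl (4R,6R)-6-[(tert-butyldimethylsilyl)oxy]-4-hydroxy-4,8-dimethylnon-7-en-2-ynoate | CCOC(=O)C#C[C@](C)(O)C[C@@H](O[Si](C)(C)C(C)(C)C)C=C(C)C | intermediate (key-step precursor)
10 | ethyl (2E)-2-[(2R,4S)-4-[(tert-butyldimethylsilyl)oxy]-2-hydroxy-2,6,6-trimethylcyclohexylidene]acetate | CCOC(=O)/C=C1\C(C)(C)C[C@H](O[Si](C)(C)C(C)(C)C)C[C@@]1(C)O | intermediate (not isolated)
11 | ethyl (2Z)-2-[(2R,4S)-4-[(tert-butyldimethylsilyl)oxy]-2-hydroxy-2,6,6-trimethylcyclohexylidene]acetate | CCOC(=O)/C=C1/C(C)(C)C[C@H](O[Si](C)(C)C(C)(C)C)C[C@@]1(C)O | intermediate (not isolated)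
12 | (6S,7aR)-6-[(tert-butyldimethylsilyl)oxy]-4,4,7a-trimethyl-5,6,7,7a-tetrahydro-1-benzofuran-2(4H)-one (O-TBS loliolide) | O=C1C=C2C(C)(C)C[C@H](O[Si](C)(C)C(C)(C)C)C[C@@]2(C)O1 | intermediate (key-step product)
13 | but-2-yn-1-ol | CC#CCO | starting material
14 | (2Z)-3-iodobut-2-en-1-ol | C/C(I)=C/CO | intermediate
15 | {[(2Z)-3-iodobut-2-en-1-yl]oxy}tri(propan-2-yl)silane | C/C(I)=C/CO[Si](C(C)C)(C(C)C)C(C)C | intermediate
16 | {(2E)-4-[(triisopropylsilyl)oxy]but-2-en-2-yl}lithium (lithium cis to the CH2O group) | C/C([Li])=C/CO[Si](C(C)C)(C(C)C)C(C)C | intermediate (not isolated)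
17 | (6S,7aR)-6-[(tert-butyldimethylsilyl)oxy]-4,4,7a-trimethyl-2-{(2Z)-4-[(triisopropylsilyl)oxy]but-2-en-2-yl}-2,4,5,6,7,7a-hexahydro-1-benzofuran-2-ol (both C8 anomers) | C/C(=C/CO[Si](C(C)C)(C(C)C)C(C)C)C1(O)C=C2C(C)(C)C[C@H](O[Si](C)(C)C(C)(C)C)C[C@@]2(C)O1 | intermediate
18 | tert-butyl(dimethyl){[(2R,6S,7aR)-4,4,7a-trimethyl-2-{(2Z)-4-[(triisopropylsilyl)oxy]but-2-en-2-yl}-2,4,5,6,7,7a-hexahydro-1-benzofuran-6-yl]oxy}silane | C/C(=C/CO[Si](C(C)C)(C(C)C)C(C)C)[C@H]1C=C2C(C)(C)C[C@H](O[Si](C)(C)C(C)(C)C)C[C@@]2(C)O1 | intermediate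
19 | (2R,6S,7aR)-2-[(2Z)-4-hydroxybut-2-en-2-yl]-4,4,7a-trimethyl-2,4,5,6,7,7a-hexahydro-1-benzofuran-6-ol | C/C(=C/CO)[C@H]1C=C2C(C)(C)C[C@H](O)C[C@@]2(C)O1 | intermediate
20 | (2Z)-3-[(2R,6S,7aR)-6-hydroxy-4,4,7a-trimethyl-2,4,5,6,7,7a-hexahydro-1-benzofuran-2-yl]but-2-enal | C/C(=C/C=O)[C@H]1C=C2C(C)(C)C[C@H](O)C[C@@]2(C)O1 | intermediate
21 | (2E,4E,6E)-2,7-dimethylocta-2,4,6-trienedial (C10-dialdehyde) | O=C/C(C)=C/C=C/C=C(\C)C=O | starting material
22 | ethyl (2E,4E,6E,8E)-4,9-dimethyl-10-oxodeca-2,4,6,8-tetraenoate | CCOC(=O)/C=C/C(C)=C/C=C/C=C(C)/C=O | intermediate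
23 | ethyl (2E,4E,6E,8E)-10-hydroxy-4,9-dimethyldeca-2,4,6,8-tetraenoate | CCOC(=O)/C=C/C(C)=C/C=C/C=C(C)/CO | intermediate
24 | ethyl (2E,4E,6E,8E)-10-bromo-4,9-dimethyldeca-2,4,6,8-tetraenoate | CCOC(=O)/C=C/C(C)=C/C=C/C=C(C)/CBr | intermediate
25 | ethyl (2E,4E,6E,8E)-10-(diethoxyphosphoryl)-4,9-dimethyldeca-2,4,6,8-tetraenoate | CCOC(=O)/C=C/C(C)=C/C=C/C=C(C)/CP(=O)(OCC)OCC | intermediate
26 | sodium salt of the C10 carbanion of 25 | [Na+].CCOC(=O)/C=C/C(C)=C/C=C/C=C(C)/[CH-]P(=O)(OCC)OCC | intermediate (not isolated)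
27 | ethyl (2E,4E,6E,8E,10E,12Z)-13-[(2R,6S,7aR)-6-hydroxy-4,4,7a-trimethyl-2,4,5,6,7,7a-hexahydro-1-benzofuran-2-yl]-4,9-dimethyltetradeca-2,4,6,8,10,12-hexaenoate | C/C(=C/C=C/C(C)=C/C=C/C=C(C)/C=C/C(=O)OCC)[C@H]1C=C2C(C)(C)C[C@H](O)C[C@@]2(C)O1 | intermediate
28 | (2E,4E,6E,8E,10E,12Z)-13-[(2R,6S,7aR)-6-hydroxy-4,4,7a-trimethyl-2,4,5,6,7,7a-hexahydro-1-benzofuran-2-yl]-4,9-dimethyltetradeca-2,4,6,8,10,12-hexaen-1-ol | C/C(=C/C=C/C(C)=C/C=C/C=C(C)/C=C/CO)[C@H]1C=C2C(C)(C)C[C@H](O)C[C@@]2(C)O1 | target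

**Count**
Total: 19 steps. Longest linear sequence: 13 steps (steps 1–7, 10–13, 18, 19, from 3-methylbut-2-enal).

**Steps most likely to fail**

1. Step 7 (Proposed new method). The C1 radical may be reduced or trapped before it adds to the hindered ynoate, hydrogen-atom transfer may go to the ynoate instead of the alkene, or the (E)-enoate may not be funnelled to the lactone. Fallback with known chemistry, from 9 back to 12: semihydrogenation of 9 (H2, Pd/CaCO3 poisoned with Pb(OAc)2, quinoline, EtOAc) gives the (Z)-enoate, which lactonises to the butenolide (5R)-5-{(2R)-2-[(tert-butyldimethylsilyl)oxy]-4-methylpent-3-en-1-yl}-5-methylfuran-2(5H)-one F1. Fe(acac)3/PhSiH3 in EtOH/(CH2OH)2 at 60 °C then performs the established hydrogen-atom-transfer Giese cyclisation onto an α,β-unsaturated lactone (6-exo-trig, same C1–C6 bond) to give the cis-fused saturated lactone (3aS,6S,7aR)-6-[(tert-butyldimethylsilyl)oxy]-4,4,7a-trimethylhexahydro-1-benzofuran-2(3H)-one F2. LiN(i-Pr)2 and PhSeBr at −78 °C give the α-selenide (3R,3aS,6S,7aR)-6-[(tert-butyldimethylsilyl)oxy]-4,4,7a-trimethyl-3-(phenylselanyl)hexahydro-1-benzofuran-2(3H)-one F3, with selenium on the convex face syn to H6. Oxidation with H2O2 and syn-elimination of the selenoxide restore C6=C7 and return the route to 12.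

2. Step 11. Hydride delivery to the furylium ion may show poor or reversed facial selectivity at C8, and hydride may also attack C10 of the extended cation. Fallback, from 12 and 15 back to 18, with the roles at C8 inverted: i-Bu2AlH (CH2Cl2, −78 °C) reduces 12 to the lactol (6S,7aR)-6-[(tert-butyldimethylsilyl)oxy]-4,4,7a-trimethyl-2,4,5,6,7,7a-hexahydro-1-benzofuran-2-ol F4, and Ac2O/pyridine gives the lactol acetate (6S,7aR)-6-[(tert-butyldimethylsilyl)oxy]-4,4,7a-trimethyl-2,4,5,6,7,7a-hexahydro-1-benzofuran-2-yl acetate F5. Iodide 15 is converted (t-BuLi; B(OMe)3; aq. KHF2) into potassium trifluoro{(2E)-4-[(triisopropylsilyl)oxy]but-2-en-2-yl}borate F6 (boron cis to the CH2O group). BF3·OEt2-promoted addition of F6 to the oxocarbenium ion from F5 forms C8–C9 and gives 18 directly. Here the carbon nucleophile, not hydride, chooses the face, so the same intrinsic facial preference gives the opposite C8 epimer to that of the main sequence, and the cation has no side-chain alkene through which C10 could be attacked.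

3. Step 18. The phosphonate anion may deprotonate the enal at C8 (the γ-position), which would epimerise C8 and erode the Z geometry at C9=C10. Fallback, from 19 and 22 back to 27, with the polarity of the coupling reversed: CBr4/PPh3 (CH2Cl2, −20 °C) converts the allylic hydroxyl of 19 selectively into the bromide (2R,6S,7aR)-2-[(2Z)-4-bromobut-2-en-2-yl]-4,4,7a-trimethyl-2,4,5,6,7,7a-hexahydro-1-benzofuran-6-ol F7, and PPh3 gives the phosphonium salt {(2Z)-3-[(2R,6S,7aR)-6-hydroxy-4,4,7a-trimethyl-2,4,5,6,7,7a-hexahydro-1-benzofuran-2-yl]but-2-en-1-yl}triphenylphosphonium bromide F8. Wittig reaction of F8 with ester aldehyde 22 (NaOMe, CH2Cl2/MeOH, 0 °C) gives 27 after separation of C11=C12 isomers, without iodine isomerisation, which would endanger the Z bond. In this mode the ring fragment never carries a carbonyl that acidifies C8–H.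

**Further compounds**
F1 | step 7 | (5R)-5-{(2R)-2-[(tert-butyldimethylsilyl)oxy]-4-methylpent-3-en-1-yl}-5-methylfuran-2(5H)-one | O=C1C=C[C@@](C)(C[C@@H](O[Si](C)(C)C(C)(C)C)C=C(C)C)O1
F2 | step 7 | (3aS,6S,7aR)-6-[(tert-butyldimethylsilyl)oxy]-4,4,7a-trimethylhexahydro-1-benzofuran-2(3H)-one | O=C1C[C@H]2C(C)(C)C[C@H](O[Si](C)(C)C(C)(C)C)C[C@@]2(C)O1
F3 | step 7 | (3R,3aS,6S,7aR)-6-[(tert-butyldimethylsilyl)oxy]-4,4,7a-trimethyl-3-(phenylselanyl)hexahydro-1-benzofuran-2(3H)-one | O=C1[C@H]([Se]c3ccccc3)[C@H]2C(C)(C)C[C@H](O[Si](C)(C)C(C)(C)C)C[C@@]2(C)O1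
F4 | step 11 | (6S,7aR)-6-[(tert-butyldimethylsilyl)oxy]-4,4,7a-trimethyl-2,4,5,6,7,7a-hexahydro-1-benzofuran-2-ol (both anomers) | OC1C=C2C(C)(C)C[C@H](O[Si](C)(C)C(C)(C)C)C[C@@]2(C)O1
F5 | step 11 | (6S,7aR)-6-[(tert-butyldimethylsilyl)oxy]-4,4,7a-trimethyl-2,4,5,6,7,7a-hexahydro-1-benzofuran-2-yl acetate (both anomers) | CC(=O)OC1C=C2C(C)(C)C[C@H](O[Si](C)(C)C(C)(C)C)C[C@@]2(C)O1
F6 | step 11 | potassium trifluoro{(2E)-4-[(triisopropylsilyl)oxy]but-2-en-2-yl}borate | [K+].C/C(=C/CO[Si](C(C)C)(C(C)C)C(C)C)[B-](F)(F)F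
F7 | step 18 | (2R,6S,7aR)-2-[(2Z)-4-bromobut-2-en-2-yl]-4,4,7a-trimethyl-2,4,5,6,7,7a-hexahydro-1-benzofuran-6-ol | C/C(=C/CBr)[C@H]1C=C2C(C)(C)C[C@H](O)C[C@@]2(C)O1
F8 | step 18 | {(2Z)-3-[(2R,6S,7aR)-6-hydroxy-4,4,7a-trimethyl-2,4,5,6,7,7a-hexahydro-1-benzofuran-2-yl]but-2-en-1-yl}triphenylphosphonium bromide | [Br-].C/C(=C/C[P+](c3ccccc3)(c3ccccc3)c3ccccc3)[C@H]1C=C2C(C)(C)C[C@H](O)C[C@@]2(C)O1
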